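**Retrosynthetic overview**
- Feature: the C8 prenyl group on ring A is para to O5, and O5 is the phenol hydrogen-bonded to the C4 ketone of ring C. The target is therefore a constitutional isomer of the O5 prenyl ether of its own 7-O-prenyl flavanone core.
- Key disconnection: the C8–C1'' bond. A Claisen shift (O5 to C6) followed by a Cope shift (C6 to C8) forms it from bis-ether 4. The trigger is Eu(fod)3, a β-diketonate complex of trivalent europium, held between C4=O and O5.
- Precursor 4 is cut at its two aryl–O–prenyl bonds: O5–prenyl (Mitsunobu on the hydrogen-bonded phenol of 3) and O7–prenyl (Mitsunobu on the free 7-OH of 1).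
- Ring order: no ring is built. Rings A, B (the phenyl group) and C, and the (2S) centre, are bought with (S)-pinocembrin 1.

Key step: step 3

Remark: commercial (S)-pinocembrin is assumed to be enantiomerically pure; because a flavanone can epimerise at C2 by reversible opening to the 2'-hydroxychalcone under carbonate bases, both O-prenylations are run under Mitsunobu conditions instead of with prenyl bromide and base.

Step 1
Reactants: 1 (S)-pinocembrin; 2 3-methylbut-2-en-1-ol
Product: 3 (2S)-5-hydroxy-7-(3-methylbut-2-enyloxy)-2-phenylchroman-4-one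
Conditions: 2 (1.05 equiv), PPh3 (1.1 equiv), DIAD (1.1 equiv), THF, 0 °C
Reagents that add atoms: 3-methylbut-2-en-1-ol, CC(C)=CCO
Why: Mitsunobu etherification, in which the free 7-OH (para to C4=O and the most acidic hydroxyl) protonates the PPh3–DIAD betaine first and its phenoxide displaces the primary allylic oxyphosphonium ion at C1 (SN2, linear ether), while the 5-OH held in a hydrogen bond to C4=O reacts far more slowly and the absence of a carbonate or hydroxide base leaves the C2–O1 bond and the (2S) centre untouched.

Step 2
Reactants: 3 (2S)-5-hydroxy-7-(3-methylbut-2-enyloxy)-2-phenylchroman-4-one; 2 3-methylbut-2-en-1-ol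
Product: 4 (2S)-5,7-bis(3-methylbut-2-enyloxy)-2-phenylchroman-4-one
Conditions: 2 (1.5 equiv), PPh3 (1.5 equiv), DIAD (1.5 equiv), THF, 0 °C to rt
Reagents that add atoms: 3-methylbut-2-en-1-ol, CC(C)=CCO
Why: Mitsunobu etherification of a hydrogen-bonded ortho-acyl phenol, a known way to 5-O-prenyl flavanones, in which an excess of betaine activates the remaining 5-OH for O-alkylation by the prenyl oxyphosphonium ion, again without a base that could open ring C to the chalcone and racemise C2.

Step 3
Reactants: 4 (2S)-5,7-bis(3-methylbut-2-enyloxy)-2-phenylchroman-4-one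
Product: 7 (2S)-5-hydroxy-8-(3-methylbut-2-enyl)-7-(3-methylbut-2-enyloxy)-2-phenylchroman-4-one, via C6 reverse-prenyl ortho-dienone 5 (not isolated), via C8 prenyl para-dienone 6 (not isolated)
Conditions: Eu(fod)3 [tris(6,6,7,7,8,8,8-heptafluoro-2,2-dimethyl-3,5-octanedionato)europium, trivalent europium] (10 mol %), acid-free CHCl3, 60 °C, sealed tube, argon; then chromatography
Reagents that add atoms: none
Why: The oxophilic europium centre binds C4=O and the O5 ether oxygen as a chelate and weakens the O5–C1'' bond, so the aromatic Claisen [3,3] shift to C6, the only open ortho position, should run near 60 °C and give dienone 5 carrying a 1,1-dimethylallyl group. In 5 the chain CH2=CH–CMe2–C6–C7=C8 is a 1,5-diene, and a Cope [3,3] shift carries the allyl unit on to C8 with its CH2 end attached (dienone 6), after which tautomerisation restores aromatic ring A with the 5-OH hydrogen-bonded to C4=O. The closest known reaction type is the Eu(fod)3-catalysed para-Claisen–Cope rearrangement of 5-O-prenyl flavanones, which is established for this substrate class. No ring is closed and no lasting stereocentre is formed: the transient sp3 centres at C6 and C8 are erased on aromatisation, and C2 takes no part under these neutral, non-basic conditions. The first selectivity needed is between the two prenyl ethers, and it is secured because only O5 can form the chelate with C4=O, whereas the O7 ether is an ordinary aryl prenyl ether that rearranges only far above this temperature. The second is that the Cope shift must be faster than enolisation of 5; crowding of the quaternary carbon on C6 between C5=O and the O7 substituent favours this, and the 6-(1,1-dimethylallyl) isomer from early enolisation should be separable by chromatography, if necessary on AgNO3-impregnated silica.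

**Compound list**
1 | (S)-pinocembrin, (2S)-5,7-dihydroxy-2-phenylchroman-4-one | O=C1C[C@@H](c2ccccc2)Oc2cc(O)cc(O)c21 | starting material
2 | 3-methylbut-2-en-1-ol (prenol) | CC(C)=CCO | starting material
3 | (2S)-5-hydroxy-7-(3-methylbut-2-enyloxy)-2-phenylchroman-4-one | CC(C)=CCOc1cc(O)c2c(c1)O[C@H](c1ccccc1)CC2=O | intermediate
4 | (2S)-5,7-bis(3-methylbut-2-enyloxy)-2-phenylchroman-4-one | CC(C)=CCOc1cc(OCC=C(C)C)c2c(c1)O[C@H](c1ccccc1)CC2=O | intermediate
5 | (2S)-6-(2-methylbut-3-en-2-yl)-7-(3-methylbut-2-enyloxy)-2-phenyl-2,3-dihydro-4H-chromene-4,5(6H)-dione, both C6 epimers | CC(C)=CCOC1=CC2=C(C(=O)C1C(C)(C)C=C)C(=O)C[C@@H](c3ccccc3)O2 | intermediate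
6 | (2S)-8-(3-methylbut-2-enyl)-7-(3-methylbut-2-enyloxy)-2-phenyl-2,3-dihydro-4H-chromene-4,5(8H)-dione, both C8 epimers | CC(C)=CCOC1=CC(=O)C2=C(O[C@H](c3ccccc3)CC2=O)C1CC=C(C)C | intermediate
7 | (2S)-5-hydroxy-8-(3-methylbut-2-enyl)-7-(3-methylbut-2-enyloxy)-2-phenylchroman-4-one | CC(C)=CCOc1cc(O)c2c(c1CC=C(C)C)O[C@H](c1ccccc1)CC2=O | target

Total step count: 3. Longest linear sequence: 3 steps (1 to 3 to 4 to 7).

**Steps most likely to fail**

Step 3 (key step). Dienone 5 may tautomerise to the phenol before the Cope shift, which leaves the allyl group at C6 in its 1,1-dimethylallyl form. The Lewis acid may also ionise a prenyl ether of the electron-rich dialkoxy ring, with loss of prenyl from O5 or O7. The fallback runs the same sigmatropic relay on a ring that is less electron-rich and carries no second allyl ether, and installs the O7 prenyl group last. It sets out from 1 and returns at 7.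
- Selective acetylation of the free 7-OH (Ac2O 1.05 equiv, pyridine, CH2Cl2, 0 °C) should give (2S)-7-acetoxy-5-hydroxy-2-phenylchroman-4-one F1.
- Mitsunobu etherification of its 5-OH with 2 (PPh3, DIAD, THF) should give (2S)-7-acetoxy-5-(3-methylbut-2-enyloxy)-2-phenylchroman-4-one F2.
- Eu(fod)3 (10 mol %) in CHCl3 at 60 °C should take F2 through (2S)-6-(2-methylbut-3-en-2-yl)-4,5-dioxo-2-phenyl-3,4,5,6-tetrahydro-2H-chromen-7-yl acetate F3 and (2S)-8-(3-methylbut-2-enyl)-4,5-dioxo-2-phenyl-3,4,5,8-tetrahydro-2H-chromen-7-yl acetate F4, neither isolated, to (2S)-7-acetoxy-5-hydroxy-8-(3-methylbut-2-enyl)-2-phenylchroman-4-one F5.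
- Methanolysis of the aryl acetate (NaHCO3, MeOH, rt) should give (2S)-5,7-dihydroxy-8-(3-methylbut-2-enyl)-2-phenylchroman-4-one F6.
- Mitsunobu etherification of its free 7-OH with 2 (1.05 equiv, PPh3, DIAD, THF, 0 °C) leads back to 7.

Step 2. Activation of the hydrogen-bonded 5-OH may be slow, so that the betaine is used up by prenol and the reduced azodicarboxylate is N-alkylated instead of the phenol. The fallback sets out from 3 and returns at 4. It replaces activation of the alcohol by silver-assisted alkylation with prenyl bromide (Ag2O, CH2Cl2, rt, in the dark), in which bromide is pulled off by silver and no soluble base is present that could open ring C. No compound outside the list is made (F0).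

Step 1. Discrimination between the 7-OH and the 5-OH may be incomplete, so that part of 1 is carried on to the bis-ether while part stays unreacted and the stoichiometry of step 2 is lost. The fallback sets out from 1 and returns at 3. It is an SN2 alkylation with prenyl bromide (1.05 equiv) and KHCO3 in DMF at rt, where bicarbonate ionises only the vinylogous-acid 7-OH and is too weak to enolise C3. No compound outside the list is made (F0).

**Further compounds**
F1 | step 3 | (2S)-7-acetoxy-5-hydroxy-2-phenylchroman-4-one | CC(=O)Oc1cc(O)c2c(c1)O[C@H](c1ccccc1)CC2=O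
F2 | step 3 | (2S)-7-acetoxy-5-(3-methylbut-2-enyloxy)-2-phenylchroman-4-one | CC(=O)Oc1cc(OCC=C(C)C)c2c(c1)O[C@H](c1ccccc1)CC2=O
F3 | step 3 | (2S)-6-(2-methylbut-3-en-2-yl)-4,5-dioxo-2-phenyl-3,4,5,6-tetrahydro-2H-chromen-7-yl acetate | CC(=O)OC1=CC2=C(C(=O)C1C(C)(C)C=C)C(=O)C[C@@H](c3ccccc3)O2
F4 | step 3 | (2S)-8-(3-methylbut-2-enyl)-4,5-dioxo-2-phenyl-3,4,5,8-tetrahydro-2H-chromen-7-yl acetate | CC(=O)OC1=CC(=O)C2=C(O[C@H](c3ccccc3)CC2=O)C1CC=C(C)C
F5 | step 3 | (2S)-7-acetoxy-5-hydroxy-8-(3-methylbut-2-enyl)-2-phenylchroman-4-one | CC(=O)Oc1cc(O)c2c(c1CC=C(C)C)O[C@H](c1ccccc1)CC2=O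
F6 | step 3 | (2S)-5,7-dihydroxy-8-(3-methylbut-2-enyl)-2-phenylchroman-4-one | CC(C)=CCc1c(O)cc(O)c2c1O[C@H](c1ccccc1)CC2=O
F0 | step 2 | none | none
F0 | step 1 | none | none
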